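**Plan** (labdane numbering: ring A = C1–C5 + C10, ring B = C5–C10, side chain C11–C16, C17 on C8, C18 = CH2OH carbon on C4, C20 = methyl on C10)

1. Retrosynthesis: C6–OH ⇒ C6 ketone (enone); trans ⇒ cis ring fusion; then C6–C7 and C8–C9 are cut together, so ring B ⇒ propyne (C7≡C8–C17) plus a cyclobutanone C5–C6(=O)–C9–C10 fused to ring A.
2. Enabling feature: C6 and C9 are 1,4-related across the ring-fusion bond C5–C10 of ring B, so they can be tied into a strained four-membered acyl–alkyl ring whose C6–C9 bond accepts the two alkyne carbons.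
3. The cyclobutanone is cut at C5–C6 and C9–C10 to an alkene (C5=C10 in ring A) and a ketene (C9=C6=O, carrying the whole side chain) that is tethered through an ether oxygen to C18; the tether is later removed with SmI2.
4. Forward order: ring A (3 steps) and side-chain diazo ester (3 steps) are joined by O–H insertion; tethered [2+2] gives the four-membered ring; nickel-catalysed propyne insertion gives ring B; C5 epimerisation, C6 reduction/inversion and deprotection finish.
5. Stereochemistry: C4 from catalyst-controlled conjugate methylation; C10 and C5 from the C18-face delivery enforced by the tether; C9 by equilibration on the cyclobutanone and retention in the key step; C5 then made trans thermodynamically; C6 by hydride attack anti to the two axial methyls followed by Mitsunobu inversion; the E-alkene from syn-carboalumination.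

Key step: step 11

Remark: compounds 1, 6, 9 and 19 are taken as commercially available; no step has been run, so all outcomes are expectations.

**Step 1**
Reactants: 1 methyl 3-oxocyclohex-1-ene-1-carboxylate
Product: 3 methyl (1S)-1-methyl-3-[(trifluoromethanesulfonyl)oxy]cyclohex-2-ene-1-carboxylate, via zinc enolate 2 (not isolated)
Conditions: Me2Zn, (CuOTf)2·C6H6 (cat.), chiral amino-acid-derived phosphine ligand (cat., enantiomer that gives the S centre), toluene, −20 °C; then Tf2O, −78 → 0 °C
Reagents that add atoms: dimethylzinc C[Zn]C; triflic anhydride O=S(=O)(OS(=O)(=O)C(F)(F)F)C(F)(F)F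
Why: Asymmetric conjugate addition of Me2Zn to the γ-keto ester under (CuOTf)2·C6H6/chiral ligand control should create the quaternary C4 centre (S, catalyst-controlled facial attack on the ester-bearing β-carbon), and O-triflation of the regiodefined zinc enolate fixes the future C5=C10 double bond.

**Step 2**
Reactants: 3 methyl (1S)-1-methyl-3-[(trifluoromethanesulfonyl)oxy]cyclohex-2-ene-1-carboxylate
Product: 4 methyl (1S)-1,3-dimethylcyclohex-2-ene-1-carboxylate
Conditions: MeMgBr, Fe(acac)3 (cat.), THF/NMP, −30 °C
Reagents that add atoms: methylmagnesium bromide C[Mg]Br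
Why: Iron-catalysed Kumada-type cross-coupling of an alkenyl triflate with MeMgBr is fast at low temperature, spares the hindered ester and installs the C10 methyl without touching the stereocentre.

**Step 3**
Reactants: 4 methyl (1S)-1,3-dimethylcyclohex-2-ene-1-carboxylate
Product: 5 [(1S)-1,3-dimethylcyclohex-2-en-1-yl]methanol
Conditions: LiAlH4, Et2O, 0 °C
Reagents that add atoms: none
Why: Hydride reduction of the ester gives the neopentyl alcohol (C18–OH) that serves as tether anchor, the isolated trisubstituted alkene being inert.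

**Step 4**
Reactants: 6 4-bromobut-1-yne
Product: 8 methyl (2E)-5-bromo-3-methylpent-2-enoate, via alkenylalane 7 (not isolated)
Conditions: Me3Al, Cp2ZrCl2 (cat.), CH2Cl2, rt; then ClCO2Me, 0 °C
Reagents that add atoms: trimethylaluminium C[Al](C)C; methyl chloroformate COC(Cl)=O
Why: Zirconium-catalysed syn-carboalumination (Negishi) puts methyl on the internal and aluminium on the terminal alkyne carbon, and acylation of the alkenylalane with retention should give the E-configured C13=C14 enoate.

**Step 5**
Reactants: 8 methyl (2E)-5-bromo-3-methylpent-2-enoate; 9 methyl 3-oxobutanoate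
Product: 10 dimethyl (5E)-2-acetyl-5-methylhept-5-enedioate
Conditions: K2CO3, NaI (cat.), acetone, reflux
Reagents that add atoms: none
Why: Acetoacetic ester alkylation (SN2 of the soft, weakly basic enolate on the primary bromide) forms the C9–C11 bond without elimination to the dienoate.

**Step 6**
Reactants: 10 dimethyl (5E)-2-acetyl-5-methylhept-5-enedioate
Product: 11 dimethyl (5E)-2-diazo-5-methylhept-5-enedioate
Conditions: 4-acetamidobenzenesulfonyl azide, DBU, MeCN, 0 °C → rt
Reagents that add atoms: 4-acetamidobenzenesulfonyl azide CC(=O)Nc1ccc(cc1)S(=O)(=O)N=[N+]=[N-]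
Why: Deacylating diazo transfer (Regitz) converts the α-substituted acetoacetate into the α-diazo ester, the acetyl group leaving on the sulfonamide.

**Step 7**
Reactants: 5 [(1S)-1,3-dimethylcyclohex-2-en-1-yl]methanol; 11 dimethyl (5E)-2-diazo-5-methylhept-5-enedioate
Product: 12 dimethyl (5E)-2-{[(1S)-1,3-dimethylcyclohex-2-en-1-yl]methoxy}-5-methylhept-5-enedioate (both C2 epimers)
Conditions: Rh2(OAc)4 (cat.), CH2Cl2, rt, slow addition of 11
Reagents that add atoms: none
Why: Carbenoid O–H insertion at Rh2(OAc)4 outpaces cyclopropanation of the trisubstituted alkene and joins the fragments as an ether; the new ether stereocentre is unselective but is erased when this carbon becomes the ketene carbon in step 9.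

**Step 8**
Reactants: 12 dimethyl (5E)-2-{[(1S)-1,3-dimethylcyclohex-2-en-1-yl]methoxy}-5-methylhept-5-enedioate
Product: 13 (5E)-2-{[(1S)-1,3-dimethylcyclohex-2-en-1-yl]methoxy}-7-methoxy-5-methyl-7-oxohept-5-enoic acid (both C2 epimers)
Conditions: LiOH (1.1 equiv), THF/H2O, 0 °C; then dilute HCl
Reagents that add atoms: lithium hydroxide [Li+].[OH-]
Why: Chemoselective saponification should hydrolyse the α-alkoxy ester, activated by the adjacent oxygen, and leave the much less electrophilic β,β-disubstituted conjugated ester.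

**Step 9**
Reactants: 13 (5E)-2-{[(1S)-1,3-dimethylcyclohex-2-en-1-yl]methoxy}-7-methoxy-5-methyl-7-oxohept-5-enoic acid
Product: 16 methyl (2E)-5-[(1S,2R,6S,9R)-2,6-dimethyl-10-oxo-8-oxatricyclo[4.4.0.0(2,9)]decan-9-yl]-3-methylpent-2-enoate, via acid chloride 14 (not isolated), via ketene 15 (not isolated)
Conditions: (COCl)2, DMF (cat.), CH2Cl2, 0 °C → rt; then slow addition to Et3N, toluene, reflux, high dilution
Reagents that add atoms: none
Why: Dehydrochlorination gives an alkoxy(alkyl)ketene that should undergo intramolecular ketene–alkene [2+2] cycloaddition in the bridged sense (carbonyl carbon C6 to the less substituted C5, C9 to the methyl-bearing C10); the C18–O tether lets the ketene reach only the C18 face of the alkene, which sets C10 and C5 relative to C4 and gives the cis-fused cyclobutanone.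

**Step 10**
Reactants: 16 methyl (2E)-5-[(1S,2R,6S,9R)-2,6-dimethyl-10-oxo-8-oxatricyclo[4.4.0.0(2,9)]decan-9-yl]-3-methylpent-2-enoate
Product: 18 methyl (2E)-5-[(1S,5S,6R,8S)-5-(acetoxymethyl)-1,5-dimethyl-7-oxobicyclo[4.2.0]octan-8-yl]-3-methylpent-2-enoate, via hydroxy ketone 17 (not isolated)
Conditions: SmI2, t-BuOH, THF, −78 °C; then Ac2O, pyridine, DMAP, rt
Reagents that add atoms: acetic anhydride CC(=O)OC(C)=O
Why: Reductive cleavage of the α-alkoxy ketone by SmI2 removes the tether and frees C18–OH; the enolisable cyclobutanone α-centre C9 should settle under the basic acetylation conditions with the side chain exo (cis to the angular methyl, trans to ring A), and the acetate keeps the hydroxyl from adding to the strained ketone.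

**Step 11**
Reactants: 18 methyl (2E)-5-[(1S,5S,6R,8S)-5-(acetoxymethyl)-1,5-dimethyl-7-oxobicyclo[4.2.0]octan-8-yl]-3-methylpent-2-enoate; 19 propyne
Product: 20 methyl (2E)-5-[(1R,4aR,5S,8aS)-5-(acetoxymethyl)-2,5,8a-trimethyl-4-oxo-1,4,4a,5,6,7,8,8a-octahydronaphthalen-1-yl]-3-methylpent-2-enoate
Conditions: Ni(cod)2 (cat.), PCy3 (cat.), toluene, 100 °C, sealed vessel, slow feed of 19
Reagents that add atoms: none
Why: Zerovalent nickel couples the cyclobutanone carbonyl and propyne by oxidative cyclisation to an oxanickelacyclopentene (C6–C7 bond, nickel on C8); strain-driven β-carbon elimination then moves C9 from C6 to nickel and C–C reductive elimination closes C8–C9, so the alkyne is inserted into the C6–C9 bond. The closest known reaction type is the nickel-catalysed intermolecular insertion of alkynes into cyclobutanones (formal [4+2] by C–C activation), which has been shown with internal alkynes. Ring B is closed by two-carbon ring expansion of the four-membered ring (4 → 6) through a seven-membered nickelacycle that contracts by C(sp2)–C(sp3) reductive elimination; no other ring forms. No new stereocentre is created: C9 passes from carbon to nickel to carbon with retention, C4, C5 and C10 are untouched, and C6 becomes the enone carbonyl. The step needs site selectivity for the C6–C9 over the C6–C5 bond, which should follow because C5 is flanked by the quaternary C4 and C10 while C9 has one quaternary neighbour, so nickel takes the less hindered carbon. It also needs the alkyne orientation with the unsubstituted terminus on the carbonyl carbon and the methyl-bearing carbon on nickel (hence C7–H and C8–CH3), and the hindered enoate and the acetate should not engage.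

**Step 12**
Reactants: 20 methyl (2E)-5-[(1R,4aR,5S,8aS)-5-(acetoxymethyl)-2,5,8a-trimethyl-4-oxo-1,4,4a,5,6,7,8,8a-octahydronaphthalen-1-yl]-3-methylpent-2-enoate
Product: 21 methyl (2E)-5-[(1R,4aS,5S,8aS)-5-(acetoxymethyl)-2,5,8a-trimethyl-4-oxo-1,4,4a,5,6,7,8,8a-octahydronaphthalen-1-yl]-3-methylpent-2-enoate
Conditions: DBU, toluene, 60 °C
Reagents that add atoms: none
Why: Base-mediated epimerisation α to the ketone (through the cross-conjugated enolate) should convert the cis- into the trans-fused decalin, favoured because a cis fusion forces a C4 substituent over ring B, with the equatorial C9 side chain also the thermodynamic arrangement.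

**Step 13**
Reactants: 21 methyl (2E)-5-[(1R,4aS,5S,8aS)-5-(acetoxymethyl)-2,5,8a-trimethyl-4-oxo-1,4,4a,5,6,7,8,8a-octahydronaphthalen-1-yl]-3-methylpent-2-enoate
Product: 22 methyl (2E)-5-[(1R,4S,4aS,5S,8aS)-5-(acetoxymethyl)-4-hydroxy-2,5,8a-trimethyl-1,4,4a,5,6,7,8,8a-octahydronaphthalen-1-yl]-3-methylpent-2-enoate
Conditions: NaBH4, CeCl3·7H2O, MeOH, −40 °C
Reagents that add atoms: none
Why: Luche 1,2-reduction should deliver hydride to C6 from the face opposite the two syn-axial methyl groups on C4 and C10, giving the axial alcohol (the C6 epimer of the target) without reducing the esters.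

**Step 14**
Reactants: 22 methyl (2E)-5-[(1R,4S,4aS,5S,8aS)-5-(acetoxymethyl)-4-hydroxy-2,5,8a-trimethyl-1,4,4a,5,6,7,8,8a-octahydronaphthalen-1-yl]-3-methylpent-2-enoate
Product: 23 methyl (2E)-5-[(1R,4R,4aS,5S,8aS)-5-(acetoxymethyl)-2,5,8a-trimethyl-4-[(4-nitrobenzoyl)oxy]-1,4,4a,5,6,7,8,8a-octahydronaphthalen-1-yl]-3-methylpent-2-enoate
Conditions: 4-nitrobenzoic acid, PPh3, DIAD, toluene, 0 °C → rt
Reagents that add atoms: 4-nitrobenzoic acid OC(=O)c1ccc(cc1)[N+](=O)[O-]
Why: Mitsunobu esterification displaces the oxyphosphonium by SN2 from the open equatorial direction and inverts C6 to the required configuration, the C18 acetate preventing closure of a tetrahydrofuran.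

**Step 15**
Reactants: 23 methyl (2E)-5-[(1R,4R,4aS,5S,8aS)-5-(acetoxymethyl)-2,5,8a-trimethyl-4-[(4-nitrobenzoyl)oxy]-1,4,4a,5,6,7,8,8a-octahydronaphthalen-1-yl]-3-methylpent-2-enoate
Product: 24 methyl (2E)-5-[(1R,4R,4aS,5S,8aS)-4-hydroxy-5-(hydroxymethyl)-2,5,8a-trimethyl-1,4,4a,5,6,7,8,8a-octahydronaphthalen-1-yl]-3-methylpent-2-enoate
Conditions: K2CO3, MeOH, rt
Reagents that add atoms: none
Why: Methanolysis (base-catalysed transesterification) removes the 4-nitrobenzoate and the acetate, while exchange at the side-chain methyl ester is degenerate, giving the target.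

**Compound list**

1 | methyl 3-oxocyclohex-1-ene-1-carboxylate | COC(=O)C1=CC(=O)CCC1 | starting material
2 | methylzinc (3S)-3-(methoxycarbonyl)-3-methylcyclohex-1-en-1-olate | C[Zn]OC1=C[C@@](C)(C(=O)OC)CCC1 | intermediate
3 | methyl (1S)-1-methyl-3-[(trifluoromethanesulfonyl)oxy]cyclohex-2-ene-1-carboxylate | O=S(=O)(OC1=C[C@@](C)(C(=O)OC)CCC1)C(F)(F)F | intermediate
4 | methyl (1S)-1,3-dimethylcyclohex-2-ene-1-carboxylate | CC1=C[C@@](C)(C(=O)OC)CCC1 | intermediate
5 | [(1S)-1,3-dimethylcyclohex-2-en-1-yl]methanol | CC1=C[C@@](C)(CO)CCC1 | intermediate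
6 | 4-bromobut-1-yne | C#CCCBr | starting material
7 | [(1E)-4-bromo-2-methylbut-1-en-1-yl]dimethylalane | C[Al](C)/C=C(\C)CCBr | intermediate
8 | methyl (2E)-5-bromo-3-methylpent-2-enoate | COC(=O)/C=C(\C)CCBr | intermediate
9 | methyl 3-oxobutanoate (methyl acetoacetate) | CC(=O)CC(=O)OC | starting material
10 | dimethyl (5E)-2-acetyl-5-methylhept-5-enedioate (racemic at C2) | COC(=O)/C=C(\C)CCC(C(C)=O)C(=O)OC | intermediate
11 | dimethyl (5E)-2-diazo-5-methylhept-5-enedioate | COC(=O)/C=C(\C)CCC(=[N+]=[N-])C(=O)OC | intermediate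
12 | dimethyl (5E)-2-{[(1S)-1,3-dimethylcyclohex-2-en-1-yl]methoxy}-5-methylhept-5-enedioate (both C2 epimers) | COC(=O)/C=C(\C)CCC(OC[C@@]1(C)CCCC(C)=C1)C(=O)OC | intermediate
13 | (5E)-2-{[(1S)-1,3-dimethylcyclohex-2-en-1-yl]methoxy}-7-methoxy-5-methyl-7-oxohept-5-enoic acid (both C2 epimers) | COC(=O)/C=C(\C)CCC(OC[C@@]1(C)CCCC(C)=C1)C(O)=O | intermediate
14 | methyl (2E)-7-chloro-6-{[(1S)-1,3-dimethylcyclohex-2-en-1-yl]methoxy}-3-methyl-7-oxohept-2-enoate (acid chloride of 13) | COC(=O)/C=C(\C)CCC(OC[C@@]1(C)CCCC(C)=C1)C(Cl)=O | intermediate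
15 | methyl (2E)-6-{[(1S)-1,3-dimethylcyclohex-2-en-1-yl]methoxy}-3-methyl-7-oxohepta-2,6-dienoate (ketene) | COC(=O)/C=C(\C)CCC(OC[C@@]1(C)CCCC(C)=C1)=C=O | intermediate
16 | methyl (2E)-5-[(1S,2R,6S,9R)-2,6-dimethyl-10-oxo-8-oxatricyclo[4.4.0.0(2,9)]decan-9-yl]-3-methylpent-2-enoate (cyclobutanone cis-fused to ring A, ether bridge from C18 to C9) | COC(=O)/C=C(\C)CC[C@]12OC[C@@]3(C)CCC[C@]2(C)[C@H]3C1=O | intermediate
17 | methyl (2E)-5-[(1S,5S,6R,8S)-5-(hydroxymethyl)-1,5-dimethyl-7-oxobicyclo[4.2.0]octan-8-yl]-3-methylpent-2-enoate | COC(=O)/C=C(\C)CC[C@@H]1C(=O)[C@H]2[C@@](C)(CO)CCC[C@@]12C | intermediate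
18 | methyl (2E)-5-[(1S,5S,6R,8S)-5-(acetoxymethyl)-1,5-dimethyl-7-oxobicyclo[4.2.0]octan-8-yl]-3-methylpent-2-enoate | COC(=O)/C=C(\C)CC[C@@H]1C(=O)[C@H]2[C@@](C)(COC(C)=O)CCC[C@@]12C | intermediate
19 | propyne | CC#C | starting material
20 | methyl (2E)-5-[(1R,4aR,5S,8aS)-5-(acetoxymethyl)-2,5,8a-trimethyl-4-oxo-1,4,4a,5,6,7,8,8a-octahydronaphthalen-1-yl]-3-methylpent-2-enoate (cis-fused) | COC(=O)/C=C(\C)CC[C@@H]1C(C)=CC(=O)[C@H]2[C@@](C)(COC(C)=O)CCC[C@@]12C | intermediate
21 | methyl (2E)-5-[(1R,4aS,5S,8aS)-5-(acetoxymethyl)-2,5,8a-trimethyl-4-oxo-1,4,4a,5,6,7,8,8a-octahydronaphthalen-1-yl]-3-methylpent-2-enoate (trans-fused) | COC(=O)/C=C(\C)CC[C@@H]1C(C)=CC(=O)[C@@H]2[C@@](C)(COC(C)=O)CCC[C@@]12C | intermediate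
22 | methyl (2E)-5-[(1R,4S,4aS,5S,8aS)-5-(acetoxymethyl)-4-hydroxy-2,5,8a-trimethyl-1,4,4a,5,6,7,8,8a-octahydronaphthalen-1-yl]-3-methylpent-2-enoate (axial C6 alcohol) | COC(=O)/C=C(\C)CC[C@@H]1C(C)=C[C@H](O)[C@@H]2[C@@](C)(COC(C)=O)CCC[C@@]12C | intermediate
23 | methyl (2E)-5-[(1R,4R,4aS,5S,8aS)-5-(acetoxymethyl)-2,5,8a-trimethyl-4-[(4-nitrobenzoyl)oxy]-1,4,4a,5,6,7,8,8a-octahydronaphthalen-1-yl]-3-methylpent-2-enoate | COC(=O)/C=C(\C)CC[C@@H]1C(C)=C[C@@H](OC(=O)c3ccc(cc3)[N+](=O)[O-])[C@@H]2[C@@](C)(COC(C)=O)CCC[C@@]12C | intermediate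
24 | methyl (2E)-5-[(1R,4R,4aS,5S,8aS)-4-hydroxy-5-(hydroxymethyl)-2,5,8a-trimethyl-1,4,4a,5,6,7,8,8a-octahydronaphthalen-1-yl]-3-methylpent-2-enoate (CNP0149445.1) | COC(=O)/C=C(\C)CC[C@@H]1C(C)=C[C@@H](O)[C@@H]2[C@@](C)(CO)CCC[C@@]12C | target

**Step count and risks**

Total step count: 15. Longest linear sequence: 12 steps (steps 4–15; the branch through steps 1–3 and 7–15 is equally long).

Steps most likely to fail:

1. Step 11. The terminal alkyne may oligomerise or cyclotrimerise on zerovalent nickel faster than it couples with the hindered ketone; the alkyl–nickel intermediate at C9 may also undergo β-hydride elimination towards C11, or nickel may cleave the C6–C5 bond instead. Fallback, setting out from 18: the two-carbon unit is delivered as ethynyltrimethylsilane, which is far less prone to oligomerisation and in which the CH terminus again bonds to C6 while silicon stabilises the carbon–nickel bond at C8. Under Ni(cod)2/PCy3 this should give the 8-trimethylsilyl cis-enone F1; DBU then gives the trans-fused silyl enone F2, and NaBH4/CeCl3·7H2O gives the axial C6 alcohol F3. Iododesilylation with N-iodosuccinimide in hexafluoroisopropanol should give, with retention, the alkenyl iodide F4, and Negishi coupling with MeZnCl and Pd(PPh3)4 installs the C8 methyl, coming back to the route at 22.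

2. Step 9. The ketene may dimerise, or cycloaddition may take the fused instead of the bridged course, before the strained tricycle closes. Fallback, setting out from 13: the acid chloride 14 is made as in step 9 and quenched with pyrrolidine to give the pyrrolidine amide F5. Tf2O with 2-fluoropyridine in CH2Cl2 converts this into the keteniminium triflate F6, a more electrophilic cumulene that does not dimerise. Its intramolecular [2+2] cycloaddition with the C5=C10 alkene under the same tether control gives the cyclobutaniminium triflate F7, and hydrolysis with aqueous NaHCO3 comes back to the route at 16.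

3. Step 14. The activated axial allylic alcohol may eliminate across C5–C6 (the axial hydrogen on C5 is anti-periplanar) to a conjugated diene, or undergo allylic transposition, instead of clean SN2 inversion. Fallback, setting out from 21: the enone is reduced under equilibrating Meerwein–Ponndorf–Verley conditions (Al(OiPr)3, iPrOH, toluene, reflux), where hydride transfer is reversible and the equatorial C6 alcohol, free of the two 1,3-diaxial methyl contacts, should accumulate. The esters exchange under these conditions, so the product is the isopropyl ester diol F8; NaOMe in MeOH then restores the methyl ester, coming back to the route at 24.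

**Further compounds**

F1 | step 11 | analogue of 20 with trimethylsilyl in place of the methyl on the ring alkene carbon C8 (cis-fused) | COC(=O)/C=C(\C)CC[C@@H]1C([Si](C)(C)C)=CC(=O)[C@H]2[C@@](C)(COC(C)=O)CCC[C@@]12C
F2 | step 11 | analogue of 21 with trimethylsilyl in place of the C8 methyl (trans-fused) | COC(=O)/C=C(\C)CC[C@@H]1C([Si](C)(C)C)=CC(=O)[C@@H]2[C@@](C)(COC(C)=O)CCC[C@@]12C
F3 | step 11 | analogue of 22 with trimethylsilyl in place of the C8 methyl (axial C6 alcohol) | COC(=O)/C=C(\C)CC[C@@H]1C([Si](C)(C)C)=C[C@H](O)[C@@H]2[C@@](C)(COC(C)=O)CCC[C@@]12C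
F4 | step 11 | analogue of 22 with iodine in place of the C8 methyl | COC(=O)/C=C(\C)CC[C@@H]1C(I)=C[C@H](O)[C@@H]2[C@@](C)(COC(C)=O)CCC[C@@]12C
F5 | step 9 | pyrrolidine amide of acid 13 (both epimers at the ether carbon) | COC(=O)/C=C(\C)CCC(OC[C@@]1(C)CCCC(C)=C1)C(=O)N1CCCC1
F6 | step 9 | keteniminium triflate derived from F5 (C9=C6=N+ pyrrolidinium) | COC(=O)/C=C(\C)CCC(OC[C@@]1(C)CCCC(C)=C1)=C=[N+]1CCCC1.[O-]S(=O)(=O)C(F)(F)F
F7 | step 9 | cyclobutaniminium triflate corresponding to 16 (C6=N+ pyrrolidinium in place of C6=O) | COC(=O)/C=C(\C)CC[C@]12OC[C@@]3(C)CCC[C@]2(C)[C@H]3C1=[N+]1CCCC1.[O-]S(=O)(=O)C(F)(F)F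
F8 | step 14 | isopropyl ester analogue of 24 (propan-2-yl in place of methyl on the side-chain ester) | CC(C)OC(=O)/C=C(\C)CC[C@@H]1C(C)=C[C@@H](O)[C@@H]2[C@@](C)(CO)CCC[C@@]12C
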